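**Conventions.** Atom numbers C1–O35 follow the heavy atoms of the target SMILES in the order written: C1 exocyclic methylene, C3 enone carbonyl, C10 cyclopentane carbinol, C13 gem-dimethyl carbon, C17–C18 bridge, C24 oxepanone carbonyl, O29 ring oxygen, C33 cyclohexane carbinol. Compound numbers are those of the steps and of the compound list. TMS = trimethylsilyl, TES = triethylsilyl, TBS = tert-butyldimethylsilyl.

## Analysis of the target

The target 49 is made of two bicyclic halves joined by the C17–C18 ethylene bridge. The left half is a cis-fused hydroazulene: the cycloheptanone C2–C3–C5–C6–C7–C13–C16 is fused at C6–C7 to the cyclopentane C6–C10. The right half is a trans-fused oxepanone–cyclohexane: the oxepane C20–C22–C23–C24–C26–O29–C30 is fused at C20–C30 to the cyclohexane C19–C20–C30–C31–C32–C33. There are eight stereocentres, C6, C7, C10, C16, C19, C20 and C30 (all R) and C33 (S); the two sets are separated by two methylene groups and cannot control each other, so each half has to be made enantiopure. On the left, H6, H7 and H16 lie on one face of the seven-membered ring, and the C10 hydroxyl (O12) sits on the face of the ring-fusion hydrogens, trans to C5 on C6 and trans to the C13 arm on C7. On the right, the C20 methyl is axial, the C18 chain on C19 is equatorial and the C33 hydroxyl is axial and syn to the C20 methyl. The sensitive groups are the α-methylene ketone C1=C2–C3=O (a Michael acceptor whose double bond can move into the ring), the two tertiary alcohols at C10 and C33, and the α-alkoxy ketone at C24. The hard points are the seven-membered carbocycle with the quaternary C13 between the stereocentres C7 and C16, a C10 carbinol whose configuration is not the one expected from methyl addition to the convex face of a cis-hydroazulenone, and an ether oxygen held between a tertiary carbon (C26) and a hindered secondary one (C30). The strategy rests on the C6/C10 pair: C5 on C6 is anti to O12 on C10 and syn to C13 on C7, which is the arrangement left when a carbon nucleophile tethered through C7 attacks C6 of a C6–C10 epoxide from the back; C2, which carries C1 next to the C3 carbonyl, is the central carbon of an acetoacetate whose methyl group is C5.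

## Retrosynthetic reasoning

**C24 ketone and the methylene ketone (49 ← 48 ← 46).** The last step is oxidation of the C24 alcohol of 48; both C24 epimers serve, so C24 never has to be controlled. The α-methylene ketone is the most fragile group and is released one step earlier from the vinylogous carbonate 46, in which C2=C3 carries a methoxy group on C3 and the ester carbon C1 on C2. Reduction of the ester and acid then turn C1 into the methylene carbon and C3 into the ketone. A β-keto ester on the seven-membered ring is therefore wanted: the ester carbon fixes the site of the methylene group, which a late methylenation of a C3 ketone with two α-methylene neighbours could not do.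

**O29–C26 (46 ← 44).** The oxepane is cut at its oxygen–tertiary carbon bond, with C26 as the inner carbon of an isopropenyl group and C24 already oxygenated. The forward closure is then a 7-exo Markovnikov addition of the C30 hydroxyl with only one possible regiochemistry. The more obvious cut to a C24–C26 epoxide of a prenyl-type chain was not used, because attack at C24 (six-membered ring) competes with attack at C26.

**C33–C34 and C18–C19 (44 ← 43 ← 42 ← 41 ← 39 ← 37 + 25).** The C34 methyl is added to a C33 ketone; the axial C20 methyl forces equatorial entry and leaves the axial hydroxyl. The halves are joined at C18–C19 by aldol addition of a regiodefined C19 enolate to the C18 aldehyde 25, followed by dehydration and conjugate reduction. The aldol was preferred to direct alkylation because a hindered enolate next to the quaternary C20 reacts reliably with an aldehyde but poorly with an unactivated alkyl halide.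

**C20–C22 (37 ← 31 + 35).** Conjugate addition of the side chain (as Grignard reagent 36) to enone 31 builds the quaternary C20 anti to the C30 silyloxy group and delivers the enolate on the C19 side, which is stored as enol silane 37. Enone 31 comes from 26 through 27, 28 and 30, with the C30 configuration set by asymmetric epoxidation; bromide 35 comes from 32 through 33 and 34.

**Left-half adjustments (25 ← 23 ← 22).** The β-keto ester 22 is capped as its methyl enol ether 23; the acetal at C18 is then converted into the aldehyde while the C10 alcohol is silylated.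

**C5–C6, the key bond (22 ← 19).** The seven-membered ring is opened between C5 and C6, giving epoxide 19 with an α-substituted acetoacetate side chain. This cut places the only ring-forming event of the left half where it also fixes C6 and carries O12 on C10 in from the epoxide. All other stereocentres of the left half (C7, C10, C16) are already in the precursor.

**C2–C3 and the epoxide (19 ← 18 ← 15 + 16).** The epoxide comes from the cyclopentene 18 by attack anti to the C7 substituent. The acetoacetate is assembled last, by acylation of ester 15 at C2 with 16. It cannot be present earlier: with C18 as a free aldehyde or alcohol, an enolisable 1,3-dicarbonyl closes onto it to a six-membered lactol or dihydropyran. For the same reason, and because a 2-alkoxyethyl nucleophile would eliminate, C18 is carried as a dimethyl acetal rather than as a benzyl ether. The acetal already has the oxidation level that the fragment union needs.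

**C16–C17 (15 ← 14 ← 13 ← 12 ← 8 + 11; 8 ← 6 + 7; 11 ← 9).** C16 is flanked by the quaternary C13, and the existing centre C7 is too remote to direct it, so it is set by a catalyst in a Mukaiyama–Michael addition of the thioacetate ketene acetal 11 to the alkylidene malonate 8. The malonate is then trimmed to the acetic ester arm (13) and the thioester is taken to the aldehyde (14) and acetal (15).

**C10–C11 and C7–C13 (6 ← 5 ← 4 ← 3 ← 1 + 2).** The C11 methyl is attached by cross-coupling of enol triflate 4, which is made from enol silane 3. Enol silane 3 is the direct product of the enantioselective Mukaiyama–Michael addition of ketene acetal 2 to cyclopentenone 1; this sets C7 and, through the position of the enol double bond, decides that the later alkene and epoxide lie between C6 and C10.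

## Alternatives that were turned down

**Alternative 1:** The right-hand quaternary carbon and the inter-half bond are cut together (C20–C22 and C18–C19). In the forward step the homoprenyl Grignard reagent A3 adds under copper catalysis to enone 31, and the magnesium enolate is trapped by the left-half aldehyde A2 to give the β-hydroxy ketone A1.
- For: it is a three-component union that makes C20 and the bridge in one flask and needs no isolated enol silane; it is one step shorter at the union than the chosen route, which performs the same two bond formations in two flasks (steps 23 and 24).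
- Against: it is a way of joining the halves, not of making them. It presupposes A2, the complete hydroazulene with its seven-membered ring and the C6/C7/C10/C16 stereocentres, which is where the target is hardest. The homoprenyl chain of A1 must later be closed to the oxepane through a hydroxy-epoxide, where six-membered closure at C24 competes with the required attack at C26. A magnesium enolate next to a new quaternary centre must also add to an enolisable aldehyde in the presence of excess Grignard reagent.
- Comparison: the alternative is stronger on convergence at the union. The chosen strategy offers a defined construction of the left half, control of the enolate stoichiometry towards the valuable aldehyde, and a side chain whose ring closure has one regiochemical outcome.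

**Alternative 2:** The right half is cut at O29–C26 and C19–C20. In the forward step Lewis-acid activation of the terminal epoxide of the acyclic diepoxy β-keto ester A5 lets the inner epoxide oxygen attack C26 and the enol carbon attack C20, giving the bicyclic keto ester A4.
- For: one step builds both rings, the quaternary C20, the trans fusion and the oxepane with the correct regiochemistry, from a precursor available in about three steps. On step count and on oxepane regiocontrol it is stronger than the right-half sequence used here.
- Against: it does nothing for the left half. A4 carries an ester on C19, so joining it to the left half means alkylating a β-keto ester at a carbon next to the quaternary C20 and then removing the ester. The free C24 hydroxyl has to be carried or protected, and cascades of this kind lose material to O-termination and rearrangement.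
- Comparison: the chosen strategy is weaker on the right half but spends its one uncertain step on the seven-membered carbocycle, and joins the halves at a C19 methine through an aldol instead of a quaternising alkylation.

**Alternative 3:** The cyclopentanol ring is cut at C6–C10. In the forward step cathodic reduction of the cycloheptadienone A7, which carries a 3-oxobutyl chain on C7, couples the ketone carbon C10 with the enone β-carbon C6 to give the hydroazulenone A6.
- For: the C10 carbinol and the ring fusion form in one reagent-free step. Ketyl–olefin closures of this kind usually place the hydroxyl trans to the new ring bond, which is what the target needs.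
- Against: A7 is cross-conjugated and offers a second β-carbon (C16), and hydrodimerisation and over-reduction compete. Two stereocentres (C6, C10) are set by one transition state with only C7 to guide it. A6 still has C16 as an sp2 carbon, so this stereocentre and the exocyclic methylene must be made later by a face-selective reduction next to the quaternary C13. A7 itself is not a short target.
- Comparison: the alternative may need fewer ring-forming operations. The chosen strategy sets C16 before ring closure under catalyst control, takes C10 from a sterically controlled epoxidation and sets C6 by an SN2 inversion whose geometry is fixed by the tether.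

Key step: step 13

Assumption: in steps 1, 7 and 17 the catalyst antipode named is the one predicted by the accepted transition-state models to give the configurations drawn; both antipodes of each catalyst are available and the antipode is exchanged, with no other change, if the observed sense is the reverse.

## Route

Step 1
Reactants: 1 cyclopent-2-en-1-one; 2 [(1-methoxy-2-methylprop-1-en-1-yl)oxy]trimethylsilane
Product: 3 methyl 2-methyl-2-[(1R)-3-(trimethylsilyloxy)cyclopent-2-en-1-yl]propanoate
Conditions: (R)-diphenylprolinol B-(o-tolyl)oxazaborolidine·Tf2NH (15 mol%), Ph3PO (20 mol%), toluene, −20 °C; pentane, filtration, no aqueous work-up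
Reagents that add atoms: none
Why: Oxazaborolidinium-catalysed enantioselective Mukaiyama–Michael addition; the bound enone is attacked on one face at C7, and silyl transfer leaves the C6=C10 enol silane, which fixes where the ring double bond will later be.

Step 2
Reactants: 3 methyl 2-methyl-2-[(1R)-3-(trimethylsilyloxy)cyclopent-2-en-1-yl]propanoate
Product: 4 methyl 2-methyl-2-[(1R)-3-(trifluoromethanesulfonyloxy)cyclopent-2-en-1-yl]propanoate
Conditions: PhNTf2, CsF, DME, rt
Reagents that add atoms: N-phenylbis(trifluoromethanesulfonimide), O=S(=O)(N(c1ccccc1)S(=O)(=O)C(F)(F)F)C(F)(F)F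
Why: Fluoride cleaves the Si–O bond and the enolate is triflated on oxygen before it can equilibrate, so the enol triflate keeps the C6=C10 regiochemistry of step 1; the hindered ester is not touched.

Step 3
Reactants: 4 methyl 2-methyl-2-[(1R)-3-(trifluoromethanesulfonyloxy)cyclopent-2-en-1-yl]propanoate
Product: 5 methyl 2-methyl-2-[(1R)-3-methylcyclopent-2-en-1-yl]propanoate
Conditions: MeMgBr, Fe(acac)3 (5 mol%), THF/NMP, −30 °C
Reagents that add atoms: methylmagnesium bromide, C[Mg]Br
Why: Iron-catalysed cross-coupling of an alkenyl triflate with a methyl Grignard reagent attaches C11 to C10; coupling is faster than addition to the neopentyl ester at this temperature.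

Step 4
Reactants: 5 methyl 2-methyl-2-[(1R)-3-methylcyclopent-2-en-1-yl]propanoate
Product: 6 2-methyl-2-[(1R)-3-methylcyclopent-2-en-1-yl]propanal
Conditions: iBu2AlH (1.05 equiv), CH2Cl2, −78 °C; aq. KNaC4H4O6
Reagents that add atoms: none
Why: Partial reduction of an α-quaternary methyl ester stops at the aluminium hemiacetal, which gives the non-enolisable aldehyde on work-up; C7 cannot epimerise.

Step 5
Reactants: 6 2-methyl-2-[(1R)-3-methylcyclopent-2-en-1-yl]propanal; 7 dimethyl propanedioate
Product: 8 dimethyl 2-{2-methyl-2-[(1R)-3-methylcyclopent-2-en-1-yl]propylidene}propanedioate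
Conditions: TiCl4, pyridine, THF, 0 °C → rt
Reagents that add atoms: none
Why: Knoevenagel condensation under TiCl4/pyridine, the variant that tolerates α-quaternary aldehydes; the malonate gives a symmetric, non-enolised acceptor with no E/Z problem.

Step 6
Reactants: 9 S-tert-butyl ethanethioate
Product: 11 {[1-(tert-butylsulfanyl)ethenyl]oxy}trimethylsilane, via lithium thioester enolate 10 (not isolated)
Conditions: LiN(iPr)2, THF, −78 °C; then Me3SiCl
Reagents that add atoms: chlorotrimethylsilane, C[Si](C)(C)Cl
Why: O-silylation of the thioester lithium enolate gives the silyl ketene thioacetal that serves as the C17–C18 nucleophile.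

Step 7
Reactants: 8 dimethyl 2-{2-methyl-2-[(1R)-3-methylcyclopent-2-en-1-yl]propylidene}propanedioate; 11 {[1-(tert-butylsulfanyl)ethenyl]oxy}trimethylsilane
Product: 12 dimethyl 2-{(3S)-5-(tert-butylsulfanyl)-2-methyl-2-[(1R)-3-methylcyclopent-2-en-1-yl]-5-oxopentan-3-yl}propanedioate
Conditions: [Cu((R,R)-t-Bu-box)](SbF6)2 (10 mol%; t-Bu-box = 2,2'-(propane-2,2-diyl)bis(4-tert-butyl-4,5-dihydrooxazole)), (CF3)2CHOH (2 equiv), toluene/CH2Cl2 3:1, −78 °C
Reagents that add atoms: none
Why: Enantioselective Mukaiyama–Michael addition to an alkylidene malonate chelated to the C2-symmetric divalent-copper complex, a reaction that works best with bulky β-substituents; the ligand, not the remote C7 centre, selects the face of C16, and the fluorinated alcohol takes the silyl group and turns the catalyst over.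

Step 8
Reactants: 12 dimethyl 2-{(3S)-5-(tert-butylsulfanyl)-2-methyl-2-[(1R)-3-methylcyclopent-2-en-1-yl]-5-oxopentan-3-yl}propanedioate
Product: 13 methyl (3R)-5-(tert-butylsulfanyl)-3-{2-[(1R)-3-methylcyclopent-2-en-1-yl]propan-2-yl}-5-oxopentanoate
Conditions: LiCl, H2O, DMSO, 140 °C
Reagents that add atoms: none
Why: Krapcho dealkoxycarbonylation (chloride attacks an ester methyl, CO2 is lost) removes one malonate ester and leaves the hindered S-tert-butyl thioester; C16 carries no acidic hydrogen and is unchanged (the descriptor changes only through the priority rules).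

Step 9
Reactants: 13 methyl (3R)-5-(tert-butylsulfanyl)-3-{2-[(1R)-3-methylcyclopent-2-en-1-yl]propan-2-yl}-5-oxopentanoate
Product: 14 methyl (3S)-3-{2-[(1R)-3-methylcyclopent-2-en-1-yl]propan-2-yl}-5-oxopentanoate
Conditions: Et3SiH, 10% Pd/C, acetone, rt
Reagents that add atoms: none
Why: Fukuyama reduction converts the thioester into the aldehyde without reducing the methyl ester or the trisubstituted alkene.

Step 10
Reactants: 14 methyl (3S)-3-{2-[(1R)-3-methylcyclopent-2-en-1-yl]propan-2-yl}-5-oxopentanoate
Product: 15 methyl (3S)-5,5-dimethoxy-3-{2-[(1R)-3-methylcyclopent-2-en-1-yl]propan-2-yl}pentanoate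
Conditions: HC(OMe)3, MeOH, pyridinium p-toluenesulfonate (cat.), rt
Reagents that add atoms: trimethyl orthoformate, COC(OC)OC
Why: Acid-catalysed acetalisation masks C18 at the aldehyde level before any 1,3-dicarbonyl is made, so an enol is never present beside a free C18 carbonyl.

Step 11
Reactants: 15 methyl (3S)-5,5-dimethoxy-3-{2-[(1R)-3-methylcyclopent-2-en-1-yl]propan-2-yl}pentanoate; 16 N-methoxy-N-methylacetamide
Product: 18 methyl (3S)-2-acetyl-5,5-dimethoxy-3-{2-[(1R)-3-methylcyclopent-2-en-1-yl]propan-2-yl}pentanoate (both C2 epimers), via lithium ester enolate 17 (not isolated)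
Conditions: LiN(iPr)2, THF, −78 °C; then 16, −78 → 0 °C; aq. NH4Cl
Reagents that add atoms: none
Why: Crossed Claisen acylation of an ester enolate by an N-methoxy-N-methylamide; the chelated tetrahedral adduct lasts until work-up, so the enolate is not quenched by the more acidic product, and both C2 epimers are used.

Step 12
Reactants: 18 methyl (3S)-2-acetyl-5,5-dimethoxy-3-{2-[(1R)-3-methylcyclopent-2-en-1-yl]propan-2-yl}pentanoate
Product: 19 methyl (3S)-2-acetyl-5,5-dimethoxy-3-{2-[(1S,2S,5R)-5-methyl-6-oxabicyclo[3.1.0]hexan-2-yl]propan-2-yl}pentanoate (both C2 epimers)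
Conditions: mCPBA, NaHCO3, CH2Cl2, 0 °C
Reagents that add atoms: 3-chloroperoxybenzoic acid, OOC(=O)c1cccc(Cl)c1
Why: Prilezhaev epoxidation of the only electron-rich alkene, on the face away from the allylic quaternary substituent on C7, puts the epoxide oxygen trans to the C13 arm.

Step 13
Reactants: 19 methyl (3S)-2-acetyl-5,5-dimethoxy-3-{2-[(1S,2S,5R)-5-methyl-6-oxabicyclo[3.1.0]hexan-2-yl]propan-2-yl}pentanoate
Product: 22 methyl 1,7-dihydroxy-5-(2,2-dimethoxyethyl)-1,4,4-trimethyl-1,2,3,3a,4,5,8,8a-octahydroazulene-6-carboxylate (enol form; cis-fused; C6/C7/C10/C16 as in 49), via sodium enolate 20 (not isolated), via sodium lithium dienolate 21 (not isolated)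
Conditions: NaH, THF, 0 °C; n-BuLi, −20 °C; then 0 °C → rt; aq. NH4Cl
Reagents that add atoms: none
Why: NaH removes the doubly activated C2 hydrogen (both C2 epimers give the same enolate 20) and n-BuLi then removes a methyl hydrogen to give dienolate 21, whose terminal carbon C5 is by far its most nucleophilic site. C5 attacks the secondary epoxide carbon C6 opposite the C6–O bond, forming C5–C6 and releasing the C10 alkoxide; the closest known reactions are the γ-alkylation of acetoacetate dianions by epoxides and intramolecular carbanion–epoxide alkylations, of which this is an extension to a seven-membered ring. The ring closes in the 7-exo-tet mode: C5, C3, C2, C16, C13, C7 and C6 form the new ring and the breaking C6–O bond lies outside it. C6 is the only new stereocentre and is set by SN2 inversion; because the tether reaches C6 from C7 on the face opposite the epoxide oxygen, C5 ends cis to the C13 arm (cis ring fusion) and trans to the oxygen, which stays on C10 with its configuration unchanged. The step needs site selectivity in the nucleophile (C5 over C2, which could close a five-membered ring) and in the electrophile (C6 over C10); the first follows from the higher charge density at the dianion terminus and from the quaternary carbon that C2 attack would have to build next to C16 and C13, the second from C10 being tertiary and reachable only through an eight-membered endo transition state. The chelated U-shaped dienolate holds C5 syn to C16 and the gem-dimethyl group on C13 compresses the tether, and both favour closure. Basic conditions without Lewis acid avoid ionisation at the tertiary C10, and the acetal is inert.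

Step 14
Reactants: 22 methyl 1,7-dihydroxy-5-(2,2-dimethoxyethyl)-1,4,4-trimethyl-1,2,3,3a,4,5,8,8a-octahydroazulene-6-carboxylate
Product: 23 methyl 1-hydroxy-5-(2,2-dimethoxyethyl)-7-methoxy-1,4,4-trimethyl-1,2,3,3a,4,5,8,8a-octahydroazulene-6-carboxylate
Conditions: Me2SO4, Cs2CO3, DMF, 0 °C → rt
Reagents that add atoms: dimethyl sulfate, COS(=O)(=O)OC
Why: O-alkylation of the β-keto ester enolate by a hard electrophile in a dipolar solvent; C-alkylation would build a quaternary C2 between C16 and C3 and does not compete, and carbonate does not deprotonate the tertiary alcohol.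

Step 15
Reactants: 23 methyl 1-hydroxy-5-(2,2-dimethoxyethyl)-7-methoxy-1,4,4-trimethyl-1,2,3,3a,4,5,8,8a-octahydroazulene-6-carboxylate
Product: 25 methyl 7-methoxy-1,4,4-trimethyl-5-(2-oxoethyl)-1-(triethylsilyloxy)-1,2,3,3a,4,5,8,8a-octahydroazulene-6-carboxylate, via α-methoxyalkyl pyridinium triflate 24 (not isolated)
Conditions: Et3SiOTf (3 equiv), 2,6-lutidine (4 equiv), CH2Cl2, −40 → 0 °C; then H2O
Reagents that add atoms: triethylsilyl trifluoromethanesulfonate, CC[Si](CC)(CC)OS(=O)(=O)C(F)(F)F
Why: The silyl triflate silylates the tertiary C10 alcohol and, with the pyridine base, converts the dimethyl acetal into an α-methoxy pyridinium salt that water hydrolyses to the aldehyde; the medium is never acidic, so the vinylogous carbonate survives.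

Step 16
Reactants: 26 3-methylcyclohex-2-en-1-one
Product: 27 7-methyl-1,4-dioxaspiro[4.5]dec-7-ene
Conditions: HOCH2CH2OH, p-TsOH (cat.), benzene, reflux, water separator
Reagents that add atoms: ethane-1,2-diol, OCCO
Why: Ketalisation of a β-substituted cyclohexenone moves the double bond out of conjugation and gives mainly the β,γ-unsaturated ketal; the conjugated isomer is removed by distillation.

Step 17
Reactants: 27 7-methyl-1,4-dioxaspiro[4.5]dec-7-ene
Product: 28 (7S,8R)-7,8-epoxy-7-methyl-1,4-dioxaspiro[4.5]decane
Conditions: 1,2:4,5-di-O-isopropylidene-D-erythro-2,3-hexodiulo-2,6-pyranose (30 mol%), KHSO5 (as 2KHSO5·KHSO4·K2SO4), K2CO3, Bu4NHSO4, MeCN/CH2(OMe)2/aq. Na2B4O7, 0 °C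
Reagents that add atoms: potassium peroxymonosulfate, [K+].OOS(=O)(=O)[O-]
Why: Shi epoxidation; the chiral dioxirane transfers oxygen to one face of the trisubstituted ring alkene through the spiro transition state established for 1-substituted cyclohexenes, which sets the future C30.

Step 18
Reactants: 28 (7S,8R)-7,8-epoxy-7-methyl-1,4-dioxaspiro[4.5]decane
Product: 30 (4R)-4-hydroxy-3-methylcyclohex-2-en-1-one, via epoxy ketone 29 (not isolated)
Conditions: 1 M HCl (cat.), THF/H2O, 0 °C → rt; then Et3N
Reagents that add atoms: none
Why: Ketal hydrolysis gives the β,γ-epoxy ketone, which opens by E1cB cleavage of the tertiary C–O bond to the γ-hydroxy enone; the C–O bond at the carbinol carbon is never broken, so its configuration is retained (a diol formed by hydration at the tertiary carbon dehydrates to the same product).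

Step 19
Reactants: 30 (4R)-4-hydroxy-3-methylcyclohex-2-en-1-one
Product: 31 (4R)-4-[(tert-butyldimethylsilyl)oxy]-3-methylcyclohex-2-en-1-one
Conditions: TBSCl, imidazole, DMF, rt
Reagents that add atoms: tert-butylchlorodimethylsilane, CC(C)(C)[Si](C)(C)Cl
Why: Silylation of the secondary allylic alcohol under standard imidazole catalysis; the bulky silyl ether later directs the conjugate addition.

Step 20
Reactants: 32 5-bromo-2-methylpent-2-ene
Product: 33 2-(2-bromoethyl)-3,3-dimethyloxirane (racemic)
Conditions: mCPBA, NaHCO3, CH2Cl2, 0 °C
Reagents that add atoms: 3-chloroperoxybenzoic acid, OOC(=O)c1cccc(Cl)c1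
Why: Prilezhaev epoxidation of the trisubstituted alkene; the racemate is used because this carbon (C24) ends as a ketone.

Step 21
Reactants: 33 2-(2-bromoethyl)-3,3-dimethyloxirane
Product: 34 5-bromo-2-methylpent-1-en-3-ol (racemic)
Conditions: Et2Al(NC9H18) (from Et2AlCl and LiNC9H18; NC9H18 = 2,2,6,6-tetramethylpiperidide), toluene, 0 °C
Reagents that add atoms: none
Why: Aluminium amide-mediated isomerisation of an epoxide to an allylic alcohol: aluminium binds the epoxide oxygen and the amide removes a hydrogen from a methyl group syn to it, giving the secondary alcohol with an isopropenyl group; the hindered base does not attack the primary bromide at 0 °C.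

Step 22
Reactants: 34 5-bromo-2-methylpent-1-en-3-ol
Product: 35 [(5-bromo-2-methylpent-1-en-3-yl)oxy](tert-butyl)dimethylsilane (racemic)
Conditions: TBSCl, imidazole, DMF, rt
Reagents that add atoms: tert-butylchlorodimethylsilane, CC(C)(C)[Si](C)(C)Cl
Why: Silylation of the secondary alcohol so that the bromide can be turned into a Grignard reagent.

Step 23
Reactants: 31 (4R)-4-[(tert-butyldimethylsilyl)oxy]-3-methylcyclohex-2-en-1-one; 35 [(5-bromo-2-methylpent-1-en-3-yl)oxy](tert-butyl)dimethylsilane
Product: 37 tert-butyl({(1R,2R)-2-{3-[(tert-butyldimethylsilyl)oxy]-4-methylpent-4-en-1-yl}-2-methyl-4-(trimethylsilyloxy)cyclohex-3-en-1-yl}oxy)dimethylsilane (C24 epimers), via alkylmagnesium bromide 36 (not isolated)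
Conditions: Mg, THF (35 → 36); then CuBr·SMe2 (10 mol%), Me3SiCl, 31, THF, −78 °C; Et3N, pentane, filtration
Reagents that add atoms: chlorotrimethylsilane, C[Si](C)(C)Cl
Why: Copper-catalysed, silyl chloride-accelerated conjugate addition of the Grignard reagent forms the quaternary C20 anti to the neighbouring silyloxy group, and the enolate is trapped regiospecifically as the C19=C33 enol silane.

Step 24
Reactants: 37 right-half enol silane; 25 left-half aldehyde
Product: 39 aldol adduct joined at C18–C19 (carbinol at C18; mixture at C18 and C19; C24 epimers), via lithium ketone enolate 38 (not isolated)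
Conditions: MeLi, THF, 0 °C → rt; then 25, −78 °C; aq. NH4Cl
Reagents that add atoms: none
Why: MeLi cleaves only the trimethylsilyl enol ether and gives the lithium enolate with the C19 regiochemistry fixed in step 23; aldol addition to the aldehyde at −78 °C is faster than attack on the vinylogous carbonate, and the new centres at C18 and C19 are erased in steps 25 and 26.

Step 25
Reactants: 39 aldol adduct
Product: 41 C18=C19 enone (alkene geometry immaterial; C24 epimers), via C18 mesylate 40 (not isolated)
Conditions: MsCl, Et3N, CH2Cl2, 0 °C; then DBU, rt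
Reagents that add atoms: none
Why: Mesylation followed by E1cB elimination of the β-mesyloxy ketone; only C19–H is placed to eliminate, so the exocyclic enone is the only product.

Step 26
Reactants: 41 C18=C19 enone
Product: 42 ketone with C19–H (C19 R, C18 chain equatorial; C24 epimers)
Conditions: [(Ph3P)CuH]6 (0.4 equiv), H2O (5 equiv), toluene, rt
Reagents that add atoms: none
Why: Copper hydride conjugate reduction of the enone leaves the isolated 1,1-disubstituted alkene and the vinylogous carbonate alone; the enolate is protonated axially on the face opposite the axial C20 methyl, which is also the thermodynamic result (equatorial chain), and any C19 epimer is equilibrated by a trace of DBU.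

Step 27
Reactants: 42 ketone
Product: 43 C33 tertiary alcohol (C33 S, hydroxyl axial; C24 epimers)
Conditions: MeMgBr, CeCl3, THF, −78 → 0 °C; aq. NH4Cl
Reagents that add atoms: methylmagnesium bromide, C[Mg]Br
Why: Cerium-promoted 1,2-addition suppresses enolisation of the hindered ketone; the axial C20 methyl blocks axial attack, so the methyl enters equatorially and the hydroxyl is left axial as in the target, and the vinylogous carbonate does not react at this temperature.

Step 28
Reactants: 43 C33 tertiary alcohol
Product: 44 tetraol with free hydroxyls at C10, C24, C30 and C33 (C24 epimers)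
Conditions: HF·pyridine, pyridine, THF, 0 °C → rt
Reagents that add atoms: none
Why: Fluoride-mediated cleavage of the two TBS ethers and the TES ether; the buffered reagent neither hydrolyses the vinylogous carbonate nor ionises the tertiary alcohols.

Step 29
Reactants: 44 tetraol
Product: 46 oxepane C24 alcohol (trans-fused; C24 epimers), via alkylmercury trifluoroacetate 45 (not isolated)
Conditions: Hg(OCOCF3)2 (1.2 equiv), CH2Cl2, −20 → 0 °C; then NaBH4, aq. NaOH, 0 °C
Reagents that add atoms: none
Why: Intramolecular alkoxymercuration: the C30 hydroxyl attacks the more substituted carbon of the mercurinium ion of the isopropenyl group (7-exo-trig, Markovnikov), the only ring size and regiochemistry available to any of the four hydroxyls, and demercuration turns the CH2Hg group into the second methyl on C26; the trans ring fusion is already fixed by C20 and C30.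

Step 30
Reactants: 46 oxepane C24 alcohol
Product: 48 α-methylene ketone with C24 alcohol (C24 epimers), via allylic alcohol enol ether 47 (not isolated)
Conditions: iBu2AlH (6 equiv), CH2Cl2, −78 → 0 °C; aq. KNaC4H4O6; then 5% aq. oxalic acid, THF, rt
Reagents that add atoms: water, O
Why: Reduction of the vinylogous carbonate gives the allylic alcohol; acid then removes the C1 hydroxyl to a methoxy-stabilised allyl cation that is hydrated at C3 and loses methanol, so the ester carbon becomes the exocyclic methylene and the ketone appears at C3 (enol ether reduction–hydrolysis in the manner of the Stork–Danheiser transposition).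

Step 31
Reactants: 48 α-methylene ketone with C24 alcohol
Product: 49 target, CNP0316622.2
Conditions: Dess–Martin periodinane, NaHCO3, CH2Cl2, rt
Reagents that add atoms: none
Why: Dess–Martin oxidation of the only secondary alcohol; both C24 epimers converge on the ketone, and the tertiary alcohols and the enone are inert.

## Compound list

1 | cyclopent-2-en-1-one | O=C1C=CCC1 | starting material
2 | [(1-methoxy-2-methylprop-1-en-1-yl)oxy]trimethylsilane | COC(O[Si](C)(C)C)=C(C)C | starting material
3 | methyl 2-methyl-2-[(1R)-3-(trimethylsilyloxy)cyclopent-2-en-1-yl]propanoate | COC(=O)C(C)(C)[C@@H]1CCC(O[Si](C)(C)C)=C1 | intermediate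
4 | methyl 2-methyl-2-[(1R)-3-(trifluoromethanesulfonyloxy)cyclopent-2-en-1-yl]propanoate | COC(=O)C(C)(C)[C@@H]1CCC(OS(=O)(=O)C(F)(F)F)=C1 | intermediate
5 | methyl 2-methyl-2-[(1R)-3-methylcyclopent-2-en-1-yl]propanoate | COC(=O)C(C)(C)[C@@H]1CCC(C)=C1 | intermediate
6 | 2-methyl-2-[(1R)-3-methylcyclopent-2-en-1-yl]propanal | O=CC(C)(C)[C@@H]1CCC(C)=C1 | intermediate
7 | dimethyl propanedioate | COC(=O)CC(=O)OC | starting material
8 | dimethyl 2-{2-methyl-2-[(1R)-3-methylcyclopent-2-en-1-yl]propylidene}propanedioate | COC(=O)C(C(=O)OC)=CC(C)(C)[C@@H]1CCC(C)=C1 | intermediate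
9 | S-tert-butyl ethanethioate | CC(=O)SC(C)(C)C | starting material
10 | lithium 1-(tert-butylsulfanyl)ethen-1-olate | [Li+].C=C([O-])SC(C)(C)C | intermediate (not isolated)
11 | {[1-(tert-butylsulfanyl)ethenyl]oxy}trimethylsilane | C=C(O[Si](C)(C)C)SC(C)(C)C | intermediate
12 | dimethyl 2-{(3S)-5-(tert-butylsulfanyl)-2-methyl-2-[(1R)-3-methylcyclopent-2-en-1-yl]-5-oxopentan-3-yl}propanedioate | COC(=O)C(C(=O)OC)[C@H](CC(=O)SC(C)(C)C)C(C)(C)[C@@H]1CCC(C)=C1 | intermediate
13 | methyl (3R)-5-(tert-butylsulfanyl)-3-{2-[(1R)-3-methylcyclopent-2-en-1-yl]propan-2-yl}-5-oxopentanoate | COC(=O)C[C@H](CC(=O)SC(C)(C)C)C(C)(C)[C@@H]1CCC(C)=C1 | intermediate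
14 | methyl (3S)-3-{2-[(1R)-3-methylcyclopent-2-en-1-yl]propan-2-yl}-5-oxopentanoate | COC(=O)C[C@H](CC=O)C(C)(C)[C@@H]1CCC(C)=C1 | intermediate
15 | methyl (3S)-5,5-dimethoxy-3-{2-[(1R)-3-methylcyclopent-2-en-1-yl]propan-2-yl}pentanoate | COC(=O)C[C@H](CC(OC)OC)C(C)(C)[C@@H]1CCC(C)=C1 | intermediate
16 | N-methoxy-N-methylacetamide | CC(=O)N(C)OC | starting material
17 | lithium enolate of 15 | [Li+].COC([O-])=C[C@H](CC(OC)OC)C(C)(C)[C@@H]1CCC(C)=C1 | intermediate (not isolated)
18 | methyl (3S)-2-acetyl-5,5-dimethoxy-3-{2-[(1R)-3-methylcyclopent-2-en-1-yl]propan-2-yl}pentanoate, C2 epimers | CC(=O)C(C(=O)OC)[C@H](CC(OC)OC)C(C)(C)[C@@H]1CCC(C)=C1 | intermediate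
19 | methyl (3S)-2-acetyl-5,5-dimethoxy-3-{2-[(1S,2S,5R)-5-methyl-6-oxabicyclo[3.1.0]hexan-2-yl]propan-2-yl}pentanoate, C2 epimers (key-step precursor) | CC(=O)C(C(=O)OC)[C@H](CC(OC)OC)C(C)(C)[C@@H]1CC[C@@]2(C)O[C@@H]12 | intermediate
20 | sodium enolate of 19 | [Na+].CC([O-])=C(C(=O)OC)[C@H](CC(OC)OC)C(C)(C)[C@@H]1CC[C@@]2(C)O[C@@H]12 | intermediate (not isolated)
21 | sodium lithium dienolate of 19 | [Li+].[Na+].C=C([O-])C(=C([O-])OC)[C@H](CC(OC)OC)C(C)(C)[C@@H]1CC[C@@]2(C)O[C@@H]12 | intermediate (not isolated)
22 | methyl 1,7-dihydroxy-5-(2,2-dimethoxyethyl)-1,4,4-trimethyl-1,2,3,3a,4,5,8,8a-octahydroazulene-6-carboxylate (enol form; 3a-H, 8a-H and 5-H cis; 1-OH cis to 8a-H; key-step product) | COC(=O)C1=C(O)C[C@@H]2[C@@H](CC[C@@]2(C)O)C(C)(C)[C@H]1CC(OC)OC | intermediate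
23 | methyl 1-hydroxy-5-(2,2-dimethoxyethyl)-7-methoxy-1,4,4-trimethyl-1,2,3,3a,4,5,8,8a-octahydroazulene-6-carboxylate (same configuration) | COC(=O)C1=C(OC)C[C@@H]2[C@@H](CC[C@@]2(C)O)C(C)(C)[C@H]1CC(OC)OC | intermediate
24 | 1-{1-methoxy-2-[hydroazulenyl]ethyl}-2,6-dimethylpyridinium triflate of the C10 TES ether of 23 | COC(=O)C1=C(OC)C[C@@H]2[C@@H](CC[C@@]2(C)O[Si](CC)(CC)CC)C(C)(C)[C@H]1CC(OC)[n+]1c(C)cccc1C.[O-]S(=O)(=O)C(F)(F)F | intermediate (not isolated)
25 | methyl 7-methoxy-1,4,4-trimethyl-5-(2-oxoethyl)-1-(triethylsilyloxy)-1,2,3,3a,4,5,8,8a-octahydroazulene-6-carboxylate (left-half aldehyde) | COC(=O)C1=C(OC)C[C@@H]2[C@@H](CC[C@@]2(C)O[Si](CC)(CC)CC)C(C)(C)[C@H]1CC=O | intermediate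
26 | 3-methylcyclohex-2-en-1-one | CC1=CC(=O)CCC1 | starting material
27 | 7-methyl-1,4-dioxaspiro[4.5]dec-7-ene | CC1=CCCC2(C1)OCCO2 | intermediate
28 | (7S,8R)-7,8-epoxy-7-methyl-1,4-dioxaspiro[4.5]decane | C[C@]12CC3(OCCO3)CC[C@H]1O2 | intermediate
29 | (3S,4R)-3,4-epoxy-3-methylcyclohexan-1-one | C[C@]12CC(=O)CC[C@H]1O2 | intermediate (not isolated)
30 | (4R)-4-hydroxy-3-methylcyclohex-2-en-1-one | O=C1C=C(C)[C@H](O)CC1 | intermediate
31 | (4R)-4-[(tert-butyldimethylsilyl)oxy]-3-methylcyclohex-2-en-1-one | O=C1C=C(C)[C@H](O[Si](C)(C)C(C)(C)C)CC1 | intermediate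
32 | 5-bromo-2-methylpent-2-ene | CC(C)=CCCBr | starting material
33 | 2-(2-bromoethyl)-3,3-dimethyloxirane (racemic) | CC1(C)OC1CCBr | intermediate
34 | 5-bromo-2-methylpent-1-en-3-ol (racemic) | CC(=C)C(O)CCBr | intermediate
35 | [(5-bromo-2-methylpent-1-en-3-yl)oxy](tert-butyl)dimethylsilane (racemic) | CC(=C)C(CCBr)O[Si](C)(C)C(C)(C)C | intermediate
36 | {3-[(tert-butyldimethylsilyl)oxy]-4-methylpent-4-en-1-yl}magnesium bromide | CC(=C)C(CC[Mg]Br)O[Si](C)(C)C(C)(C)C | intermediate (not isolated)
37 | tert-butyl({(1R,2R)-2-{3-[(tert-butyldimethylsilyl)oxy]-4-methylpent-4-en-1-yl}-2-methyl-4-(trimethylsilyloxy)cyclohex-3-en-1-yl}oxy)dimethylsilane, C24 epimers | C[Si](C)(C)OC1=C[C@@](C)(CCC(O[Si](C)(C)C(C)(C)C)C(C)=C)[C@H](O[Si](C)(C)C(C)(C)C)CC1 | intermediate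
38 | lithium (3R,4R)-4-(TBS-oxy)-3-[3-(TBS-oxy)-4-methylpent-4-en-1-yl]-3-methylcyclohex-1-en-1-olate | [Li+].[O-]C1=C[C@@](C)(CCC(O[Si](C)(C)C(C)(C)C)C(C)=C)[C@H](O[Si](C)(C)C(C)(C)C)CC1 | intermediate (not isolated)
39 | aldol adduct: 25 bonded through C18 (carbinol) to C19 of the (C20 R, C30 R) cyclohexanone; mixture at C18, C19, C24 | COC(=O)C1=C(OC)C[C@@H]2[C@@H](CC[C@@]2(C)O[Si](CC)(CC)CC)C(C)(C)[C@H]1CC(O)C1[C@@](C)(CCC(O[Si](C)(C)C(C)(C)C)C(C)=C)[C@H](O[Si](C)(C)C(C)(C)C)CCC1=O | intermediate
40 | C18 methanesulfonate of 39 | COC(=O)C1=C(OC)C[C@@H]2[C@@H](CC[C@@]2(C)O[Si](CC)(CC)CC)C(C)(C)[C@H]1CC(OS(C)(=O)=O)C1[C@@](C)(CCC(O[Si](C)(C)C(C)(C)C)C(C)=C)[C@H](O[Si](C)(C)C(C)(C)C)CCC1=O | intermediate (not isolated)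
41 | C18=C19 enone (2-alkylidenecyclohexanone; C24 epimers) | COC(=O)C1=C(OC)C[C@@H]2[C@@H](CC[C@@]2(C)O[Si](CC)(CC)CC)C(C)(C)[C@H]1CC=C1[C@@](C)(CCC(O[Si](C)(C)C(C)(C)C)C(C)=C)[C@H](O[Si](C)(C)C(C)(C)C)CCC1=O | intermediate
42 | C33 ketone with C19 R, C20 R, C30 R (C18 chain equatorial; C24 epimers) | COC(=O)C1=C(OC)C[C@@H]2[C@@H](CC[C@@]2(C)O[Si](CC)(CC)CC)C(C)(C)[C@H]1CC[C@@H]1[C@@](C)(CCC(O[Si](C)(C)C(C)(C)C)C(C)=C)[C@H](O[Si](C)(C)C(C)(C)C)CCC1=O | intermediate
43 | C33 tertiary alcohol (C33 S, axial OH; silyl ethers at C10, C24, C30; C24 epimers) | COC(=O)C1=C(OC)C[C@@H]2[C@@H](CC[C@@]2(C)O[Si](CC)(CC)CC)C(C)(C)[C@H]1CC[C@@H]1[C@@](C)(CCC(O[Si](C)(C)C(C)(C)C)C(C)=C)[C@H](O[Si](C)(C)C(C)(C)C)CC[C@]1(C)O | intermediate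
44 | tetraol (free OH at C10, C24, C30, C33; isopropenyl carbinol side chain; C24 epimers) | COC(=O)C1=C(OC)C[C@@H]2[C@@H](CC[C@@]2(C)O)C(C)(C)[C@H]1CC[C@@H]1[C@@](C)(CCC(O)C(C)=C)[C@H](O)CC[C@]1(C)O | intermediate
45 | oxepane with CH2HgOCOCF3 on C26 (mixture at C24 and C26) | COC(=O)C1=C(OC)C[C@@H]2[C@@H](CC[C@@]2(C)O)C(C)(C)[C@H]1CC[C@@H]1[C@@]2(C)CCC(O)C(C)(C[Hg]OC(=O)C(F)(F)F)O[C@@H]2CC[C@]1(C)O | intermediate (not isolated)
46 | trans-fused 2,2-dimethyloxepan-3-ol joined to the vinylogous carbonate left half (C24 epimers) | COC(=O)C1=C(OC)C[C@@H]2[C@@H](CC[C@@]2(C)O)C(C)(C)[C@H]1CC[C@@H]1[C@@]2(C)CCC(O)C(C)(C)O[C@@H]2CC[C@]1(C)O | intermediate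
47 | allylic alcohol enol ether (C1 hydroxymethyl on C2, methoxy on C3; C24 epimers) | OCC1=C(OC)C[C@@H]2[C@@H](CC[C@@]2(C)O)C(C)(C)[C@H]1CC[C@@H]1[C@@]2(C)CCC(O)C(C)(C)O[C@@H]2CC[C@]1(C)O | intermediate (not isolated)
48 | 24-hydroxy analogue of the target (α-methylene ketone; C24 epimers) | C=C1C(=O)C[C@@H]2[C@@H](CC[C@@]2(C)O)C(C)(C)[C@H]1CC[C@@H]1[C@@]2(C)CCC(O)C(C)(C)O[C@@H]2CC[C@]1(C)O | intermediate
49 | CNP0316622.2 (C6 R, C7 R, C10 R, C16 R, C19 R, C20 R, C30 R, C33 S) | C=C1C(=O)C[C@@H]2[C@@H](CC[C@@]2(C)O)C(C)(C)[C@H]1CC[C@@H]1[C@@]2(C)CCC(=O)C(C)(C)O[C@@H]2CC[C@]1(C)O | target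

## Step count and least certain steps

Total: 31 steps. Longest linear sequence: 22 steps (steps 1–5, 7–15 and 24–31). The right half contributes 13 steps in its own line (16–19, 23, 24–31); step 6 and steps 20–22 are short side branches.

**Step 13 (key step).** The seven-membered closure at the hindered C6 may be slower than other reactions of the dianion. These are attack through C2 on the same carbon (five-membered closure), base-induced isomerisation of the epoxide to an allylic alcohol by removal of a C9 or C11 hydrogen, and proton transfer that returns the monoanion. Fallback, from 12 back to 25: one ester of malonate 12 is saponified (KOH, 1 equiv, MeOH, 0 °C) to the malonic half acid F1, which is converted with (COCl)2 into the acid chloride F2 and with CH2N2 into the diazoketone F3. Rh2(OAc)4 in CH2Cl2 adds the carbene carbon (the future C5) across the C6=C10 alkene from the face of the tether, giving the cyclopropyl ketone F4. Aqueous HClO4 in acetone then cleaves the C5–C10 bond at the tertiary carbon with inversion to the hydroxy β-keto ester F5, which has the same C5–C6 bond, cis fusion and C10 configuration as 22. O-methylation (Me2SO4, Cs2CO3) gives the enol ether F6, silylation (Et3SiOTf, 2,6-lutidine) gives the silyl ether F7, and Fukuyama reduction (Et3SiH, Pd/C) returns to aldehyde 25. The cyclopropanation delivers C5 to the same face as the dianion would, so the stereochemical argument is unchanged.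

**Step 7.** Turnover may be slow or facial selectivity eroded, because the β-substituent is larger than a tert-butyl group and carries its own stereocentre, so a mismatch with the ligand is possible. Fallback, from 6 back to 14: Horner–Wadsworth–Emmons reaction of aldehyde 6 with the diethyl phosphonoacetyl derivative of (4S)-4-phenyl-1,3-oxazolidin-2-one (LiCl, iPr2NEt, MeCN) gives the (E)-enoyl imide F8. Vinylmagnesium bromide with CuBr·SMe2 (THF, −78 → −20 °C) adds to the chelated s-cis imide on the face away from the phenyl group, giving the vinyl adduct F9. Magnesium methoxide (MeMgBr, MeOH, 0 °C) releases the auxiliary and gives the methyl ester F10. 9-Borabicyclo[3.3.1]nonane hydroborates only the vinyl group, and NaBO3 oxidation gives the primary alcohol F11, which is oxidised at once (Dess–Martin), before it can lactonise, to aldehyde 14.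

**Step 24.** The hindered enolate may remove an α-hydrogen from aldehyde 25 instead of adding to it, and the adduct may revert on warming. Fallback, from 25 back to 42: aldehyde 25 is reduced (NaBH4, MeOH, 0 °C) to the primary alcohol F12 and converted (I2, PPh3, imidazole) into the primary iodide F13. Lithium enolate 38, generated from 37 as in step 24, is alkylated with F13 in THF/HMPA (−78 → 0 °C), and C19 is equilibrated (NaOMe, MeOH) to ketone 42; steps 24–26 are replaced.

**Step 29.** The mercury salt may attack the tetrasubstituted vinylogous carbonate alkene, or trifluoroacetate may capture the mercurinium ion faster than the seven-membered ring closes. Fallback, from 44 back to 46: tetraol 44 is cyclised with I2 and NaHCO3 in MeCN at 0 °C, in the same 7-exo Markovnikov mode but under reversible iodonium formation, to the iodomethyl oxepane F14; the C–I bond is then reduced with Bu3SnH and azobisisobutyronitrile (toluene, 80 °C) to give 46.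

## Further compounds

F1 | step 13 | malonic half acid from 12 (C2 epimers) | OC(=O)C(C(=O)OC)[C@H](CC(=O)SC(C)(C)C)C(C)(C)[C@@H]1CCC(C)=C1
F2 | step 13 | acid chloride of F1 | ClC(=O)C(C(=O)OC)[C@H](CC(=O)SC(C)(C)C)C(C)(C)[C@@H]1CCC(C)=C1
F3 | step 13 | diazoketone, methyl 4-diazo-3-oxobutanoate substituted at C2 | [N-]=[N+]=CC(=O)C(C(=O)OC)[C@H](CC(=O)SC(C)(C)C)C(C)(C)[C@@H]1CCC(C)=C1
F4 | step 13 | cyclopropyl ketone with C5 bridging C6 and C10 | COC(=O)C1C(=O)[C@@H]3[C@@H]2[C@@H](CC[C@@]23C)C(C)(C)[C@H]1CC(=O)SC(C)(C)C
F5 | step 13 | hydroxy β-keto ester, thioester analogue of 22 | COC(=O)C1=C(O)C[C@@H]2[C@@H](CC[C@@]2(C)O)C(C)(C)[C@H]1CC(=O)SC(C)(C)C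
F6 | step 13 | methyl enol ether of F5 | COC(=O)C1=C(OC)C[C@@H]2[C@@H](CC[C@@]2(C)O)C(C)(C)[C@H]1CC(=O)SC(C)(C)C
F7 | step 13 | C10 triethylsilyl ether of F6 | COC(=O)C1=C(OC)C[C@@H]2[C@@H](CC[C@@]2(C)O[Si](CC)(CC)CC)C(C)(C)[C@H]1CC(=O)SC(C)(C)C
F8 | step 7 | (4S)-3-{(2E)-4-methyl-4-[(1R)-3-methylcyclopent-2-en-1-yl]pent-2-enoyl}-4-phenyl-1,3-oxazolidin-2-one | O=C(/C=C/C(C)(C)[C@@H]1CCC(C)=C1)N1[C@@H](c2ccccc2)COC1=O
F9 | step 7 | vinyl conjugate adduct of F8 | O=C(C[C@H](C=C)C(C)(C)[C@@H]1CCC(C)=C1)N1[C@@H](c2ccccc2)COC1=O
F10 | step 7 | methyl 3-{2-[(1R)-3-methylcyclopent-2-en-1-yl]propan-2-yl}pent-4-enoate (C3 as in 14) | COC(=O)C[C@H](C=C)C(C)(C)[C@@H]1CCC(C)=C1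
F11 | step 7 | methyl 5-hydroxy-3-{2-[(1R)-3-methylcyclopent-2-en-1-yl]propan-2-yl}pentanoate (C3 as in 14) | COC(=O)C[C@H](CCO)C(C)(C)[C@@H]1CCC(C)=C1
F12 | step 24 | primary alcohol from 25 (C18 hydroxyl) | COC(=O)C1=C(OC)C[C@@H]2[C@@H](CC[C@@]2(C)O[Si](CC)(CC)CC)C(C)(C)[C@H]1CCO
F13 | step 24 | primary iodide from F12 (C18 iodide) | COC(=O)C1=C(OC)C[C@@H]2[C@@H](CC[C@@]2(C)O[Si](CC)(CC)CC)C(C)(C)[C@H]1CCI
F14 | step 29 | iodomethyl oxepane (CH2I on C26; mixture at C24 and C26) | COC(=O)C1=C(OC)C[C@@H]2[C@@H](CC[C@@]2(C)O)C(C)(C)[C@H]1CC[C@@H]1[C@@]2(C)CCC(O)C(C)(CI)O[C@@H]2CC[C@]1(C)O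
A1 | alternative 1 | β-hydroxy ketone joining left half and cyclohexanone | C=C1[C@@H](O[Si](C(C)C)(C(C)C)C(C)C)C[C@@H]2[C@@H](CC[C@@]2(C)O[Si](CC)(CC)CC)C(C)(C)[C@H]1C[C@@H](O)[C@@H]1[C@@](C)(CCC=C(C)C)[C@H](O[Si](C)(C)C(C)(C)C)CCC1=O
A2 | alternative 1 | left-half aldehyde with C3 triisopropylsilyl ether and exocyclic methylene | C=C1[C@@H](O[Si](C(C)C)(C(C)C)C(C)C)C[C@@H]2[C@@H](CC[C@@]2(C)O[Si](CC)(CC)CC)C(C)(C)[C@H]1CC=O
A3 | alternative 1 | (4-methylpent-3-en-1-yl)magnesium bromide | CC(C)=CCC[Mg]Br
A4 | alternative 2 | trans-fused oxepane–cyclohexanone β-keto ester with free C24 hydroxyl | COC(=O)[C@@H]1[C@@]2(C)CC[C@@H](O)C(C)(C)O[C@@H]2CCC1=O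
A5 | alternative 2 | methyl 6,7:10,11-diepoxy-7,11-dimethyl-3-oxododecanoate | COC(=O)CC(=O)CC[C@H]1O[C@]1(C)CC[C@H]1OC1(C)C
A6 | alternative 3 | cis-fused hydroazulenone with C10 tertiary alcohol | O=C1C[C@@H]2[C@@H](CC[C@@]2(C)O)C(C)(C)C(CCOCc3ccccc3)=C1CO[Si](C)(C)C(C)(C)C
A7 | alternative 3 | cross-conjugated cycloheptadienone with 3-oxobutyl chain on C7 | O=C1C=C[C@@H](CCC(C)=O)C(C)(C)C(CCOCc2ccccc2)=C1CO[Si](C)(C)C(C)(C)C
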